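**Retrosynthetic overview**
1. The aldehyde goes on last, by Pd-catalysed reductive carbonylation of a stereodefined tetrasubstituted enol triflate, rather than by olefination of a ring ketone.
2. The side chain is joined at C15–C16 by B-alkyl Suzuki coupling of a ring-bound (E)-vinyl iodide with a hydroborated vinyl epoxide; the epoxide comes from Sharpless epoxidation of nerol.
3. The Z-alkene geometry and the hydroxypropyl arm come from a temporary ring: ethyl vinyl ketone annulation, Baeyer–Villiger ring expansion to a seven-membered enol lactone, then reductive opening.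
4. The ring stereotriad is relayed from one carbinol (C10, Davis hydroxylation): hydroxyl-directed conjugate methylation builds quaternary C11, and the resulting regiodefined enolate sets C6.
5. Ring order: the cyclohexane is present from the start; a cyclohexenone is fused on (step 6), expanded to the oxepinone (step 7) and opened (step 8); the oxirane is made on the side-chain piece (step 10) and carried to the end.

Assumption: the oxirane is read from the SMILES as the cis (nerol-type, 18R,19S) epoxide and made as drawn; the facial sense of the oxaziridine in step 2 is taken from the 2-methyl-1-tetralone enolate model, and the (+)-antipode would be used if it proved opposite.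

Locants in the text: C10 = ring C(OH)CH3, C11 = ring quaternary carbon, C6 = ring CH, C7 = ring alkene carbon, C2/C1 = exocyclic alkene carbon/CHO, C3 = CH2OH carbon, C12–C17 = chain carbons towards the oxirane.

**Step 1**
Reactants: 1 3-ethoxycyclohex-2-en-1-one
Product: 3 3-ethoxy-6-methylcyclohex-2-en-1-one (racemic), via lithium dienolate 2 (not isolated)
Conditions: LDA, THF, −78 °C; MeI, −78 → 0 °C
Reagents that add atoms: iodomethane, CI
Why: Stork–Danheiser kinetic α'-deprotonation of the vinylogous ester followed by SN2 methylation of the cross-conjugated enolate; the new stereocentre is racemic and is erased again by enolisation in step 2.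

**Step 2**
Reactants: 3 3-ethoxy-6-methylcyclohex-2-en-1-one
Product: 5 (6S)-3-ethoxy-6-hydroxy-6-methylcyclohex-2-en-1-one, via sodium enolate 4 (not isolated)
Conditions: NaHMDS, THF, −78 °C; (−)-[(8,8-dichlorocamphoryl)sulfonyl]oxaziridine, −78 °C; aq NH4Cl
Reagents that add atoms: (−)-[(8,8-dichlorocamphoryl)sulfonyl]oxaziridine, CC1(C)C2CCC13CS(=O)(=O)N4OC34C2(Cl)Cl
Why: Davis asymmetric enolate hydroxylation, in which the chiral N-sulfonyloxaziridine transfers oxygen to one face of the tetrasubstituted sodium enolate and so sets the tertiary carbinol (future C10, S) that later relays all ring stereochemistry.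

**Step 3**
Reactants: 5 (6S)-3-ethoxy-6-hydroxy-6-methylcyclohex-2-en-1-one; 6 5-bromopent-2-yne
Product: 9 (4S)-4-hydroxy-4-methyl-3-(pent-3-yn-1-yl)cyclohex-2-en-1-one, via pent-3-yn-1-ylmagnesium bromide 7 (not isolated), via magnesium alkoxide adduct 8 (not isolated)
Conditions: 6, Mg, THF, rt (2.5 equiv of 7); 5, THF, 0 °C → rt; then 1 M HCl, THF, 0 °C
Reagents that add atoms: water, O
Why: Stork–Danheiser transposition, that is Grignard 1,2-addition to the vinylogous ester carbonyl (one extra equivalent is spent on the free hydroxyl) and acid hydrolysis of the enol ether with β-elimination of the new tertiary alcohol, which gives the 3-substituted enone without touching the C10 stereocentre.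

**Step 4**
Reactants: 9 (4S)-4-hydroxy-4-methyl-3-(pent-3-yn-1-yl)cyclohex-2-en-1-one
Product: 11 (3S,4S)-3,4-dimethyl-3-(pent-3-yn-1-yl)-1,4-bis(trimethylsilyloxy)cyclohex-1-ene, via aluminium enolate 10 (not isolated)
Conditions: AlMe3 (3.5 equiv), CH2Cl2, −78 → 0 °C; TMSOTf (2.5 equiv), −78 °C; cold aq NaHCO3
Reagents that add atoms: trimethylaluminium, C[Al](C)C; trimethylsilyl trifluoromethanesulfonate, C[Si](C)(C)OS(=O)(=O)C(F)(F)F
Why: Proposed new method: AlMe3 converts the C10 hydroxyl into a dimethylaluminium alkoxide that delivers methyl to C11 through a five-membered O–Al–CH3···C11 transition state on the oxygen face while a second AlMe3 activates the carbonyl, so the new quaternary centre carries CH3 cis to the C10 oxygen and the regiodefined aluminium enolate is then O-silylated; the closest known reaction types are the hydroxyl-directed syn-selective AlMe3 conjugate methylation of γ-hydroxy enones (p-quinols) and the silyl trapping of aluminium enolates from copper-catalysed AlR3 additions that create quaternary centres.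

**Step 5**
Reactants: 11 (3S,4S)-3,4-dimethyl-3-(pent-3-yn-1-yl)-1,4-bis(trimethylsilyloxy)cyclohex-1-ene; 12 pent-1-en-3-one (ethyl vinyl ketone)
Product: 14 (2S,3S,4S)-4-hydroxy-3,4-dimethyl-2-(3-oxopentyl)-3-(pent-3-yn-1-yl)cyclohexan-1-one, via O-silyl diketone 13 (not isolated)
Conditions: TiCl4, CH2Cl2, −78 °C; then 1 M HCl, THF, rt
Reagents that add atoms: none
Why: Mukaiyama–Michael addition of the regiodefined silyl enol ether to the TiCl4-activated enone, which enters C6 axially, anti to the pseudoaxial C11 pentynyl chain and past the C10 oxygen rather than the C10 methyl, so the new chain ends up cis to the C11 methyl and the C10 oxygen; the acid work-up removes both silyl groups.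

**Step 6**
Reactants: 14 (2S,3S,4S)-4-hydroxy-3,4-dimethyl-2-(3-oxopentyl)-3-(pent-3-yn-1-yl)cyclohexan-1-one
Product: 16 (4aR,5S,6S)-6-hydroxy-1,5,6-trimethyl-5-(pent-3-yn-1-yl)-4,4a,5,6,7,8-hexahydronaphthalen-2(3H)-one, via ketol 15 (not isolated)
Conditions: pyrrolidine (0.3 equiv), AcOH (0.3 equiv), toluene, 60 °C
Reagents that add atoms: none
Why: Second half of a Robinson annulation (amine-catalysed intramolecular aldol condensation through the enamine of the unhindered ethyl ketone), run without strong base so that C6 does not epimerise; the temporary ring ties the ethyl-ketone carbonyl to the C6 side of the new tetrasubstituted alkene.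

**Step 7**
Reactants: 16 (4aR,5S,6S)-6-hydroxy-1,5,6-trimethyl-5-(pent-3-yn-1-yl)-4,4a,5,6,7,8-hexahydronaphthalen-2(3H)-one
Product: 17 seven-membered enol lactone (16 with a ring oxygen inserted between C=O and the methyl-bearing alkene carbon)
Conditions: mCPBA (1.1 equiv), Na2HPO4, CH2Cl2, 0 °C → rt
Reagents that add atoms: 3-chloroperbenzoic acid, O=C(OO)c1cccc(Cl)c1
Why: Baeyer–Villiger oxidation in which the electron-rich alkenyl carbon migrates in preference to the primary alkyl carbon, giving the enol lactone with the ring oxygen necessarily cis to C6; one equivalent of buffered peracid limits over-oxidation of the enol ester.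

**Step 8**
Reactants: 17 seven-membered enol lactone
Product: 19 (1Z)-1-[(2R,3S,4S)-4-hydroxy-2-(3-hydroxypropyl)-3,4-dimethyl-3-(pent-3-yn-1-yl)cyclohexylidene]ethyl trifluoromethanesulfonate, via lithium enolate alkoxide 18 (not isolated)
Conditions: LiBHEt3 (3.3 equiv), THF, −78 → −40 °C; PhNTf2 (1.1 equiv), −78 → 0 °C; aq NH4Cl
Reagents that add atoms: N-phenylbis(trifluoromethanesulfonimide), O=S(=O)(N(c1ccccc1)S(=O)(=O)C(F)(F)F)C(F)(F)F
Why: Proposed new method: hydride adds to the activated enol-ester carbonyl, the hemiacetal collapses to a lithium enolate whose geometry (O cis to C6) is inherited from the ring plus an aldehyde that is reduced at once to the primary alkoxide, and PhNTf2 then O-triflates the enolate, so one operation gives the hydroxypropyl arm and the stereodefined tetrasubstituted enol triflate; the closest known reaction types are the cleavage of enol esters to regiodefined enolates by organolithiums and the triflation of enolates generated by hydride conjugate reduction.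

**Step 9**
Reactants: 19 (1Z)-1-[(2R,3S,4S)-4-hydroxy-2-(3-hydroxypropyl)-3,4-dimethyl-3-(pent-3-yn-1-yl)cyclohexylidene]ethyl trifluoromethanesulfonate
Product: 21 (1Z)-1-{(2R,3S,4S)-4-hydroxy-2-(3-hydroxypropyl)-3-[(3E)-4-iodopent-3-en-1-yl]-3,4-dimethylcyclohexylidene}ethyl trifluoromethanesulfonate, via alkenylzirconocene 20 (not isolated)
Conditions: Cp2Zr(H)Cl (4 equiv), THF, 50 °C; I2, THF, 0 °C
Reagents that add atoms: iodine, II
Why: Schwartz hydrozirconation–iodination, with syn addition of Zr–H, equilibration under excess reagent to the less hindered methyl-bearing alkenyl carbon and iodinolysis with retention, which gives the (E)-2-iodoalkene; the two hydroxyls only consume extra reagent and the enol triflate is inert.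

**Step 10**
Reactants: 22 nerol [(2Z)-3,7-dimethylocta-2,6-dien-1-ol]
Product: 23 [(2R,3S)-3-methyl-3-(4-methylpent-3-en-1-yl)oxiran-2-yl]methanol
Conditions: Ti(OiPr)4 (5 mol %), D-(−)-diethyl tartrate (6 mol %), t-BuOOH, 4 Å MS, CH2Cl2, −20 °C
Reagents that add atoms: tert-butyl hydroperoxide, CC(C)(C)OO
Why: Katsuki–Sharpless asymmetric epoxidation of the (Z)-allylic alcohol, where the D-(−)-tartrate catalyst delivers oxygen to the face that gives the (2R,3S) cis-epoxide (mirror image of the L-(+)-tartrate series) and leaves the remote trisubstituted alkene untouched.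

**Step 11**
Reactants: 23 [(2R,3S)-3-methyl-3-(4-methylpent-3-en-1-yl)oxiran-2-yl]methanol
Product: 24 (2S,3S)-3-methyl-3-(4-methylpent-3-en-1-yl)oxirane-2-carbaldehyde
Conditions: TEMPO (10 mol %), PhI(OAc)2, CH2Cl2, rt
Reagents that add atoms: none
Why: TEMPO/PhI(OAc)2 (oxoammonium) oxidation of the primary alcohol to the aldehyde under neutral conditions, which neither opens the epoxide nor epimerises the epoxide CH (the descriptor changes only through CIP priorities).

**Step 12**
Reactants: 24 (2S,3S)-3-methyl-3-(4-methylpent-3-en-1-yl)oxirane-2-carbaldehyde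
Product: 25 (2S,3R)-3-ethenyl-2-methyl-2-(4-methylpent-3-en-1-yl)oxirane
Conditions: Ph3PCH3Br, KOt-Bu, THF, 0 °C; then 24, −78 → 0 °C
Reagents that add atoms: methyltriphenylphosphonium bromide, C[P+](c1ccccc1)(c1ccccc1)c1ccccc1.[Br-]
Why: Wittig methylenation of the epoxy aldehyde with the non-stabilised ylide at low temperature, which creates the vinyl group without touching either epoxide stereocentre.

**Step 13**
Reactants: 25 (2S,3R)-3-ethenyl-2-methyl-2-(4-methylpent-3-en-1-yl)oxirane; 21 vinyl iodide from step 9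
Product: 27 (1Z)-1-[(2R,3S,4S)-4-hydroxy-2-(3-hydroxypropyl)-3,4-dimethyl-3-{(3E)-4-methyl-6-[(2R,3S)-3-methyl-3-(4-methylpent-3-en-1-yl)oxiran-2-yl]hex-3-en-1-yl}cyclohexylidene]ethyl trifluoromethanesulfonate, via B-alkyl-9-BBN 26 (not isolated)
Conditions: 25, 9-BBN dimer, THF, 0 °C → rt; then 21, Pd(dppf)Cl2 (5 mol %), AsPh3, Cs2CO3, DMF/H2O, rt
Reagents that add atoms: none
Why: Anti-Markovnikov hydroboration of the monosubstituted vinyl group by 9-BBN (the trisubstituted alkene is too hindered) and B-alkyl Suzuki–Miyaura coupling at the vinyl iodide, which reacts far faster than the hindered tetrasubstituted enol triflate and couples with retention of the E geometry; no stereocentre is formed or touched.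

**Step 14**
Reactants: 27 coupled enol triflate
Product: 28 (2Z)-2-[(2R,3S,4S)-4-hydroxy-2-(3-hydroxypropyl)-3,4-dimethyl-3-{(3E)-4-methyl-6-[(2R,3S)-3-methyl-3-(4-methylpent-3-en-1-yl)oxiran-2-yl]hex-3-en-1-yl}cyclohexylidene]propanal (CNP0179098.1)
Conditions: Pd(PPh3)4 (10 mol %), CO (3 atm), Bu3SnH (slow addition), THF, 50 °C
Reagents that add atoms: carbon monoxide, [C-]#[O+]
Why: Palladium-catalysed reductive carbonylation (Stille-type formylation) of the enol triflate by oxidative addition, CO insertion and hydride transfer from Bu3SnH with retention of alkene geometry, which installs the aldehyde cis to C6 (Z) as the last step with the epoxide, the trisubstituted alkenes and both free hydroxyls as spectators.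

**Compound list**
1 | 3-ethoxycyclohex-2-en-1-one | CCOC1=CC(=O)CCC1 | starting material
2 | lithium 5-ethoxycyclohexa-1,5-dien-1-olate (kinetic dienolate of 1) | [Li]OC1=CCCC(OCC)=C1 | intermediate
3 | 3-ethoxy-6-methylcyclohex-2-en-1-one (racemic) | CCOC1=CC(=O)C(C)CC1 | intermediate
4 | sodium 5-ethoxy-2-methylcyclohexa-1,5-dien-1-olate | [Na]OC1=C(C)CCC(OCC)=C1 | intermediate
5 | (6S)-3-ethoxy-6-hydroxy-6-methylcyclohex-2-en-1-one | O=C1C=C(OCC)CC[C@]1(C)O | intermediate
6 | 5-bromopent-2-yne | CC#CCCBr | starting material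
7 | pent-3-yn-1-ylmagnesium bromide | CC#CCC[Mg]Br | intermediate
8 | (6S)-3-ethoxy-6-methyl-1-(pent-3-yn-1-yl)cyclohex-2-ene-1,6-diol, present as its magnesium alkoxide, C1 epimers | CCOC1=CC(O)(CCC#CC)[C@@](C)(O)CC1 | intermediate
9 | (4S)-4-hydroxy-4-methyl-3-(pent-3-yn-1-yl)cyclohex-2-en-1-one | O=C1C=C(CCC#CC)[C@@](C)(O)CC1 | intermediate
10 | bis(dimethylaluminium) enolate/alkoxide of (3S,4S)-4-hydroxy-3,4-dimethyl-3-(pent-3-yn-1-yl)cyclohexanone | CC#CCC[C@@]1(C)C=C(O[Al](C)C)CC[C@]1(C)O[Al](C)C | intermediate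
11 | (3S,4S)-3,4-dimethyl-3-(pent-3-yn-1-yl)-1,4-bis(trimethylsilyloxy)cyclohex-1-ene | CC#CCC[C@@]1(C)C=C(O[Si](C)(C)C)CC[C@]1(C)O[Si](C)(C)C | intermediate
12 | pent-1-en-3-one (ethyl vinyl ketone) | C=CC(=O)CC | starting material
13 | (2S,3S,4S)-3,4-dimethyl-2-(3-oxopentyl)-3-(pent-3-yn-1-yl)-4-(trimethylsilyloxy)cyclohexan-1-one | CC#CCC[C@@]1(C)[C@H](CCC(=O)CC)C(=O)CC[C@]1(C)O[Si](C)(C)C | intermediate
14 | (2S,3S,4S)-4-hydroxy-3,4-dimethyl-2-(3-oxopentyl)-3-(pent-3-yn-1-yl)cyclohexan-1-one | CC#CCC[C@@]1(C)[C@H](CCC(=O)CC)C(=O)CC[C@]1(C)O | intermediate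
15 | bicyclic ketol (aldol adduct of 14, new carbinol and methine centres undefined) | CC#CCC[C@@]1(C)[C@@H]2CCC(=O)C(C)C2(O)CC[C@]1(C)O | intermediate
16 | (4aR,5S,6S)-6-hydroxy-1,5,6-trimethyl-5-(pent-3-yn-1-yl)-4,4a,5,6,7,8-hexahydronaphthalen-2(3H)-one | CC#CCC[C@@]1(C)[C@@H]2CCC(=O)C(C)=C2CC[C@]1(C)O | intermediate
17 | seven-membered enol lactone: 16 with a ring O between C=O and C(CH3)= (2-benzoxepin-3-one skeleton, ring-fusion CH R, C(CH3)(pentynyl) S, C(OH)CH3 S) | CC#CCC[C@@]1(C)[C@@H]2CCC(=O)OC(C)=C2CC[C@]1(C)O | intermediate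
18 | trilithium (Z)-enolate/bis-alkoxide from reductive opening of 17 | CC#CCC[C@@]1(C)[C@H](CCCO[Li])/C(=C(/C)O[Li])CC[C@]1(C)O[Li] | intermediate
19 | (1Z)-1-[(2R,3S,4S)-4-hydroxy-2-(3-hydroxypropyl)-3,4-dimethyl-3-(pent-3-yn-1-yl)cyclohexylidene]ethyl trifluoromethanesulfonate | CC#CCC[C@@]1(C)[C@H](CCCO)/C(=C(/C)OS(=O)(=O)C(F)(F)F)CC[C@]1(C)O | intermediate
20 | (E)-alkenylzirconocene chloride from 19 (Zr on the methyl-bearing alkene carbon; hydroxyls drawn free) | Cl[Zr](C1C=CC=C1)(C1C=CC=C1)/C(C)=C/CC[C@@]1(C)[C@H](CCCO)/C(=C(/C)OS(=O)(=O)C(F)(F)F)CC[C@]1(C)O | intermediate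
21 | (1Z)-1-{(2R,3S,4S)-4-hydroxy-2-(3-hydroxypropyl)-3-[(3E)-4-iodopent-3-en-1-yl]-3,4-dimethylcyclohexylidene}ethyl trifluoromethanesulfonate | I/C(C)=C/CC[C@@]1(C)[C@H](CCCO)/C(=C(/C)OS(=O)(=O)C(F)(F)F)CC[C@]1(C)O | intermediate
22 | nerol, (2Z)-3,7-dimethylocta-2,6-dien-1-ol | CC(C)=CCC/C(C)=C\CO | starting material
23 | [(2R,3S)-3-methyl-3-(4-methylpent-3-en-1-yl)oxiran-2-yl]methanol | CC(C)=CCC[C@]1(C)O[C@@H]1CO | intermediate
24 | (2S,3S)-3-methyl-3-(4-methylpent-3-en-1-yl)oxirane-2-carbaldehyde | CC(C)=CCC[C@]1(C)O[C@@H]1C=O | intermediate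
25 | (2S,3R)-3-ethenyl-2-methyl-2-(4-methylpent-3-en-1-yl)oxirane | CC(C)=CCC[C@]1(C)O[C@@H]1C=C | intermediate
26 | 9-{2-[(2R,3S)-3-methyl-3-(4-methylpent-3-en-1-yl)oxiran-2-yl]ethyl}-9-borabicyclo[3.3.1]nonane | CC(C)=CCC[C@]1(C)O[C@@H]1CCB1C2CCCC1CCC2 | intermediate
27 | (1Z)-1-[(2R,3S,4S)-4-hydroxy-2-(3-hydroxypropyl)-3,4-dimethyl-3-{(3E)-4-methyl-6-[(2R,3S)-3-methyl-3-(4-methylpent-3-en-1-yl)oxiran-2-yl]hex-3-en-1-yl}cyclohexylidene]ethyl trifluoromethanesulfonate | CC(C)=CCC[C@]1(C)O[C@@H]1CC/C(C)=C/CC[C@@]1(C)[C@H](CCCO)/C(=C(/C)OS(=O)(=O)C(F)(F)F)CC[C@]1(C)O | intermediate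
28 | CNP0179098.1, (2Z)-2-[(2R,3S,4S)-4-hydroxy-2-(3-hydroxypropyl)-3,4-dimethyl-3-{(3E)-4-methyl-6-[(2R,3S)-3-methyl-3-(4-methylpent-3-en-1-yl)oxiran-2-yl]hex-3-en-1-yl}cyclohexylidene]propanal | CC(C)=CCC[C@]1(C)O[C@@H]1CC/C(C)=C/CC[C@@]1(C)[C@H](CCCO)/C(=C(/C)C=O)CC[C@]1(C)O | target

**Totals**
Total step count: 14. Longest linear sequence: 11 steps (steps 1–9, 13, 14); the side-chain piece takes 3 steps (10–12).

**Three steps most likely to fail**

Step 4. The directed methyl transfer must build a quaternary carbon next to the fully substituted carbinol carbon; 1,2-addition or no reaction are the likely failure modes. The fallback sets out from 5 and comes back at 14; it reverses the order of the two C11 substituents and chooses the face by sterics instead of delivery. MeMgBr followed by aqueous HCl converts 5 into (4S)-4-hydroxy-3,4-dimethylcyclohex-2-en-1-one F1. TESOTf/2,6-lutidine gives its triethylsilyl ether F2. Copper-catalysed conjugate addition of Grignard reagent 7 (CuBr·SMe2, TMSCl, HMPA, THF, −78 °C) anti to the silyloxy group gives the trimethylsilyl enol ether F3. The Mukaiyama–Michael reaction with 12 (TiCl4) gives the O-triethylsilyl diketone F4, and HF·pyridine frees the carbinol to rejoin the route at 14.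

Step 8. The one-pot hydride opening and triflation is unprecedented as a whole, and the primary alkoxide or an intramolecular aldol could interfere. The fallback sets out from 17 and comes back at 19. KOt-Bu (2.1 equiv, THF, −78 °C) opens the enol lactone by transesterification to the potassium enolate, which still has the ring-derived geometry. PhNTf2 gives the enol triflate tert-butyl ester F5, and DIBAL (CH2Cl2, −78 → 0 °C) reduces the ester to the primary alcohol 19.

Step 14. Reductive carbonylation of a hindered tetrasubstituted enol triflate on the complete molecule may give simple triflate reduction or be slow. The fallback sets out from 27 and ends at 28; it goes through the ester oxidation level. Pd(OAc)2/dppp, CO (1 atm), MeOH, Et3N, DMF, 60 °C gives the methyl (Z)-enoate F6. DIBAL (CH2Cl2, −78 °C) gives the allylic alcohol F7, and MnO2 (CH2Cl2, rt) oxidises only the allylic hydroxyl to give 28.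

**Further compounds**
F1 | step 4 | (4S)-4-hydroxy-3,4-dimethylcyclohex-2-en-1-one | O=C1C=C(C)[C@@](C)(O)CC1
F2 | step 4 | (4S)-3,4-dimethyl-4-(triethylsilyloxy)cyclohex-2-en-1-one | O=C1C=C(C)[C@@](C)(O[Si](CC)(CC)CC)CC1
F3 | step 4 | (3S,4S)-3,4-dimethyl-3-(pent-3-yn-1-yl)-4-(triethylsilyloxy)-1-(trimethylsilyloxy)cyclohex-1-ene | CC#CCC[C@@]1(C)C=C(O[Si](C)(C)C)CC[C@]1(C)O[Si](CC)(CC)CC
F4 | step 4 | (2S,3S,4S)-3,4-dimethyl-2-(3-oxopentyl)-3-(pent-3-yn-1-yl)-4-(triethylsilyloxy)cyclohexan-1-one | CC#CCC[C@@]1(C)[C@H](CCC(=O)CC)C(=O)CC[C@]1(C)O[Si](CC)(CC)CC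
F5 | step 8 | enol triflate tert-butyl ester (19 with CO2t-Bu in place of CH2OH) | CC#CCC[C@@]1(C)[C@H](CCC(=O)OC(C)(C)C)/C(=C(/C)OS(=O)(=O)C(F)(F)F)CC[C@]1(C)O
F6 | step 14 | methyl (Z)-enoate (28 with CO2CH3 in place of CHO) | CC(C)=CCC[C@]1(C)O[C@@H]1CC/C(C)=C/CC[C@@]1(C)[C@H](CCCO)/C(=C(/C)C(=O)OC)CC[C@]1(C)O
F7 | step 14 | allylic alcohol (28 with CH2OH in place of CHO) | CC(C)=CCC[C@]1(C)O[C@@H]1CC/C(C)=C/CC[C@@]1(C)[C@H](CCCO)/C(=C(/C)CO)CC[C@]1(C)O
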